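Ring B is closed last. Its O2–C3 bond is formed from the C1 formyl oxygen and a propynyl group on C4a, which sit cis across C7a=C4a of a fully substituted cyclopentadiene (ring C). One gold-catalysed operation closes the pyran 6-endo and discharges the pyrylium by loss of the acidic C1' proton, which also creates the exocyclic C6=C1' enone. The precursor is a cyclopenta-1,4-diene carrying CO2Me (C5), propynyl (C4a), CHO (C7a), the 2-oxoalkyl chain (C6) and the silylated C7 carbinol. C7 comes from (S)-citramalic acid and C3' from an Evans methylation. The acidic side-chain ketone is unveiled one step before cyclisation.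

Key step: step 15

Remark: atom labels (C1, O2, C3, C4, C4a, C5, C6, C7, C7a, side chain C1' onwards) follow the cyclopenta[c]pyran numbering of the target; 6–8 are written as one enol tautomer, and 22 and 23 are carried as mixtures of C2' epimers that converge in step 14.

Step 1
Reactants: 1 (S)-citramalic acid
Product: 2 2-[(4S)-2,2,4-trimethyl-5-oxo-1,3-dioxolan-4-yl]acetic acid
Conditions: Me2C(OMe)2, TsOH·H2O (cat.), rt
Reagents that add atoms: 2,2-dimethoxypropane, COC(C)(C)OC
Why: Acid-catalysed transacetalisation closes the five-membered dioxolanone on the tertiary alpha-hydroxy acid, which masks the C7 hydroxyl, activates the carboxyl that becomes C6 and leaves the CH2CO2H arm free, without touching a bond to the stereocentre.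

Step 2
Reactants: 2 2-[(4S)-2,2,4-trimethyl-5-oxo-1,3-dioxolan-4-yl]acetic acid; 3 potassium methyl malonate
Product: 5 methyl 4-[(4S)-2,2,4-trimethyl-5-oxo-1,3-dioxolan-4-yl]-3-oxobutanoate, via acyl imidazolide 4 (not isolated)
Conditions: CDI, THF, rt; then KO2CCH2CO2Me, MgCl2, Et3N, THF, rt to 45 °C; aq. citric acid
Reagents that add atoms: none
Why: Masamune–Brooks homologation, in which the acyl imidazolide is C-acylated by magnesium methyl malonate and the adduct decarboxylates on acidic work-up, adds C5 and the ester carbon while the less electrophilic dioxolanone carbonyl should survive.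

Step 3
Reactants: 5 methyl 4-[(4S)-2,2,4-trimethyl-5-oxo-1,3-dioxolan-4-yl]-3-oxobutanoate
Product: 6 methyl (4S)-2,4-dihydroxy-4-methyl-5-oxocyclopent-1-ene-1-carboxylate
Conditions: KOtBu (2.1 equiv), THF, 0 °C to rt; then 1 M HCl
Reagents that add atoms: none
Why: Dieckmann (intramolecular Claisen) condensation, in which the beta-keto ester carbon C5 attacks the activated dioxolanone carbonyl C6 in a 5-exo-trig closure with loss of acetone, is driven by formation of the strongly acidic triacylmethane enolate, and the quaternary stereocentre cannot epimerise.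

Step 4
Reactants: 6 methyl (4S)-2,4-dihydroxy-4-methyl-5-oxocyclopent-1-ene-1-carboxylate
Product: 8 methyl (4S)-2-hydroxy-4-methyl-5-oxo-4-[(triethylsilyl)oxy]cyclopent-1-ene-1-carboxylate, via bis-silyl ether 7 (not isolated)
Conditions: Et3SiOTf (2.5 equiv), 2,6-lutidine, CH2Cl2, −78 to 0 °C; aqueous work-up at pH 4
Reagents that add atoms: triethylsilyl triflate, CC[Si](CC)(CC)OS(=O)(=O)C(F)(F)F
Why: Silylation with the silyl triflate reaches the hindered tertiary hydroxyl, and the enol silyl ether formed at the same time is a labile vinylogous silyl ester that hydrolyses on work-up.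

Step 5
Reactants: 8 methyl (4S)-2-hydroxy-4-methyl-5-oxo-4-[(triethylsilyl)oxy]cyclopent-1-ene-1-carboxylate
Product: 9 methyl (4S)-4-methyl-5-oxo-4-[(triethylsilyl)oxy]-2-{[(trifluoromethyl)sulfonyl]oxy}cyclopent-1-ene-1-carboxylate
Conditions: Tf2O, iPr2NEt, CH2Cl2, −78 °C; used crude
Reagents that add atoms: triflic anhydride, O=S(=O)(OS(=O)(=O)C(F)(F)F)C(F)(F)F
Why: Enol triflate formation on the 2-acyl-1,3-dione enolate should take place at the oxygen on C4a, which is flanked by CH2, and not at the oxygen on C6 beside the quaternary silyloxy carbon.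

Step 6
Reactants: 9 methyl (4S)-4-methyl-5-oxo-4-[(triethylsilyl)oxy]-2-{[(trifluoromethyl)sulfonyl]oxy}cyclopent-1-ene-1-carboxylate; 10 propyne
Product: 11 methyl (4S)-4-methyl-5-oxo-2-(prop-1-yn-1-yl)-4-[(triethylsilyl)oxy]cyclopent-1-ene-1-carboxylate
Conditions: propyne (excess), PdCl2(PPh3)2 (5 mol %), CuI (10 mol %), iPr2NEt, THF, 0 °C to rt
Reagents that add atoms: none
Why: Sonogashira coupling works because zerovalent palladium adds readily to the electron-poor vinylogous acyl triflate, the tertiary amine cannot displace the triflate, and the silyl ether and ester are inert.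

Step 7
Reactants: 11 methyl (4S)-4-methyl-5-oxo-2-(prop-1-yn-1-yl)-4-[(triethylsilyl)oxy]cyclopent-1-ene-1-carboxylate
Product: 13 methyl (3S)-2-bromo-4-formyl-3-methyl-5-(prop-1-yn-1-yl)-3-[(triethylsilyl)oxy]cyclopenta-1,4-diene-1-carboxylate, via dienaminone 12 (not isolated)
Conditions: Me2NCH(OtBu)2, PhMe, 50 °C; evaporate; (COBr)2, CH2Cl2, −40 to 0 °C; then aq. NaHCO3, THF, 0 °C
Reagents that add atoms: N,N-dimethylformamide di-tert-butyl acetal, CN(C)C(OC(C)(C)C)OC(C)(C)C; oxalyl bromide, O=C(Br)C(Br)=O; water, O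
Why: The ring CH2 at C7a is vinylogously acidified by the C6 ketone and the ester, so the formamide acetal condenses there, and oxalyl bromide then activates the vinylogous amide oxygen so that bromide takes its place at C6 as in the halogenation stage of a Vilsmeier–Arnold haloformylation, after which hydrolysis of the iminium salt frees the C1 aldehyde with the ring double bonds at C6=C5 and C4a=C7a.

Step 8
Reactants: 14 (4S)-4-benzyl-1,3-oxazolidin-2-one; 15 octanoyl chloride
Product: 16 (4S)-4-benzyl-3-octanoyl-1,3-oxazolidin-2-one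
Conditions: n-BuLi, THF, −78 °C; then 15, −78 to 0 °C
Reagents that add atoms: none
Why: N-Acylation of the lithiated oxazolidinone by the acid chloride is a standard preparation of the imide.

Step 9
Reactants: 16 (4S)-4-benzyl-3-octanoyl-1,3-oxazolidin-2-one
Product: 17 (4S)-4-benzyl-3-[(2S)-2-methyloctanoyl]-1,3-oxazolidin-2-one
Conditions: NaN(SiMe3)2, THF, −78 °C; MeI, −78 °C
Reagents that add atoms: iodomethane, CI
Why: In this Evans alkylation the chelated Z sodium enolate is methylated on the face opposite the benzyl group of the (S)-auxiliary, which sets the 2S centre that becomes C3', and the minor diastereomer should be removable by chromatography.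

Step 10
Reactants: 17 (4S)-4-benzyl-3-[(2S)-2-methyloctanoyl]-1,3-oxazolidin-2-one; 18 4-methoxybenzyl alcohol
Product: 19 4-methoxybenzyl (2S)-2-methyloctanoate
Conditions: 18, n-BuLi, THF, 0 °C; then 17, 0 °C; aq. NH4Cl
Reagents that add atoms: none
Why: Alkoxide transesterification of the N-acyl oxazolidinone at its exocyclic carbonyl releases the auxiliary at 0 °C without enolising the alpha stereocentre.

Step 11
Reactants: 19 4-methoxybenzyl (2S)-2-methyloctanoate
Product: 20 1-methoxy-4-({[(3S)-3-methylnon-1-en-2-yl]oxy}methyl)benzene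
Conditions: Cp2TiMe2 (2.5 equiv), PhMe, 65 °C, dark
Reagents that add atoms: dimethyltitanocene, C[Ti](C)(C1C=CC=C1)C1C=CC=C1
Why: Petasis methylenation turns the ester carbonyl into a 1-alkoxyvinyl group through a titanium methylidene under non-basic conditions, so C3' keeps its configuration.

Step 12
Reactants: 13 methyl (3S)-2-bromo-4-formyl-3-methyl-5-(prop-1-yn-1-yl)-3-[(triethylsilyl)oxy]cyclopenta-1,4-diene-1-carboxylate; 20 1-methoxy-4-({[(3S)-3-methylnon-1-en-2-yl]oxy}methyl)benzene
Product: 22 methyl (3R)-4-formyl-2-{(2RS,3S)-2-[(4-methoxybenzyl)oxy]-3-methylnonyl}-3-methyl-5-(prop-1-yn-1-yl)-3-[(triethylsilyl)oxy]cyclopenta-1,4-diene-1-carboxylate, via B-alkyl-9-BBN 21 (not isolated)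
Conditions: 20 (1.5 equiv), 9-BBN (1.4 equiv), THF, rt; aq. K3PO4; then 13, PdCl2(dppf) (10 mol %), AsPh3, DMF, rt
Reagents that add atoms: none
Why: Hydroboration places boron on the terminal carbon of the enol ether, and the beta-alkoxy alkylborane then undergoes B-alkyl Suzuki–Miyaura coupling with the activated vinyl bromide at C6, which forms the C6–C1' bond with the chain at the non-acidic alcohol oxidation level and with a carbinol centre whose configuration is irrelevant.

Step 13
Reactants: 22 methyl (3R)-4-formyl-2-{(2RS,3S)-2-[(4-methoxybenzyl)oxy]-3-methylnonyl}-3-methyl-5-(prop-1-yn-1-yl)-3-[(triethylsilyl)oxy]cyclopenta-1,4-diene-1-carboxylate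
Product: 23 methyl (3R)-4-formyl-2-[(2RS,3S)-2-hydroxy-3-methylnonyl]-3-methyl-5-(prop-1-yn-1-yl)-3-[(triethylsilyl)oxy]cyclopenta-1,4-diene-1-carboxylate
Conditions: DDQ, CH2Cl2/pH 7 buffer, 0 °C
Reagents that add atoms: none
Why: Oxidative cleavage of the 4-methoxybenzyl ether by DDQ under buffered conditions should leave the tertiary silyl ether, the aldehyde, the alkyne and the electron-poor diene untouched.

Step 14
Reactants: 23 methyl (3R)-4-formyl-2-[(2RS,3S)-2-hydroxy-3-methylnonyl]-3-methyl-5-(prop-1-yn-1-yl)-3-[(triethylsilyl)oxy]cyclopenta-1,4-diene-1-carboxylate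
Product: 24 methyl (3R)-4-formyl-3-methyl-2-[(3S)-3-methyl-2-oxononyl]-5-(prop-1-yn-1-yl)-3-[(triethylsilyl)oxy]cyclopenta-1,4-diene-1-carboxylate
Conditions: Dess–Martin periodinane (1.2 equiv), NaHCO3, CH2Cl2, 0 °C; used at once
Reagents that add atoms: none
Why: Dess–Martin oxidation converts both carbinol epimers into the C2' ketone under buffered conditions that should not epimerise C3', and the acidic keto aldehyde is taken on directly so that it has no time to self-condense or lactonise onto the ester.

Step 15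
Reactants: 24 methyl (3R)-4-formyl-3-methyl-2-[(3S)-3-methyl-2-oxononyl]-5-(prop-1-yn-1-yl)-3-[(triethylsilyl)oxy]cyclopenta-1,4-diene-1-carboxylate
Product: 25 methyl (6Z,7R)-3,7-dimethyl-6-[(3S)-3-methyl-2-oxononylidene]-7-[(triethylsilyl)oxy]-6,7-dihydrocyclopenta[c]pyran-5-carboxylate
Conditions: Ph3PAuNTf2 (5 mol %), 4 Å MS, CH2Cl2, rt
Reagents that add atoms: none
Why: Cationic monovalent gold coordinates the C4≡C3 alkyne, the formyl oxygen on C7a attacks the methyl-bearing carbon C3 anti to gold in a 6-endo-dig closure of ring B, and the 4-aurated pyrylium is neutralised by loss of a C1' proton (alpha to the ketone and vinylogous to the pyrylium through C6=C5) before protodeauration at C4 frees the catalyst, so the step is an isomerisation. The closest known reaction type is the gold- or silver-catalysed cycloisomerisation of 2-alkynyl enals and 2-alkynylbenzaldehydes to pyrylium species, combined with anhydrobase formation from an alkylpyrylium ion. No stereocentre is formed and C7 is untouched; the C6=C1' bond should settle as the Z isomer, in which the acyl group lies beside the sp3 carbon C7 and away from the coplanar C5 ester, and the push-pull character of the product lets the geometry equilibrate. 6-endo attack must beat 5-exo attack, which is secured by the aromatic pyrylium being formed and by the wide exocyclic angles of five-membered ring C, which bring the formyl oxygen nearer the distal carbon and would make a 5/5-fused furan strained. The formyl oxygen must also beat the C5 ester carbonyl, whose adduct has no productive exit under dry conditions with the non-nucleophilic NTf2 counter-ion and can revert, whereas the formyl adduct is drained by proton loss. The C7 oxygen stays silylated so that it neither binds the catalyst nor interferes in the preceding steps.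

Step 16
Reactants: 25 methyl (6Z,7R)-3,7-dimethyl-6-[(3S)-3-methyl-2-oxononylidene]-7-[(triethylsilyl)oxy]-6,7-dihydrocyclopenta[c]pyran-5-carboxylate
Product: 26 methyl (6Z,7R)-7-hydroxy-3,7-dimethyl-6-[(3S)-3-methyl-2-oxononylidene]-6,7-dihydrocyclopenta[c]pyran-5-carboxylate
Conditions: HF·pyridine, pyridine, THF, 0 °C to rt
Reagents that add atoms: none
Why: Buffered fluoride cleavage of the tertiary triethylsilyl ether is mild enough for the vinylogous ester chromophore and C3', and the freed hydroxyl can hydrogen-bond to the C2' carbonyl, which holds the Z geometry.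

Compound list
1 | (S)-citramalic acid | OC(=O)C[C@](C)(O)C(O)=O | starting material
2 | 2-[(4S)-2,2,4-trimethyl-5-oxo-1,3-dioxolan-4-yl]acetic acid | OC(=O)C[C@]1(C)OC(C)(C)OC1=O | intermediate
3 | potassium methyl malonate | COC(=O)CC(=O)[O-].[K+] | starting material
4 | 1-{[(4S)-2,2,4-trimethyl-5-oxo-1,3-dioxolan-4-yl]acetyl}-1H-imidazole | O=C(C[C@]1(C)OC(C)(C)OC1=O)n1ccnc1 | intermediate
5 | methyl 4-[(4S)-2,2,4-trimethyl-5-oxo-1,3-dioxolan-4-yl]-3-oxobutanoate | COC(=O)CC(=O)C[C@]1(C)OC(C)(C)OC1=O | intermediate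
6 | methyl (4S)-2,4-dihydroxy-4-methyl-5-oxocyclopent-1-ene-1-carboxylate | COC(=O)C1=C(O)C[C@](C)(O)C1=O | intermediate
7 | methyl (4S)-4-methyl-5-oxo-2,4-bis[(triethylsilyl)oxy]cyclopent-1-ene-1-carboxylate | COC(=O)C1=C(O[Si](CC)(CC)CC)C[C@](C)(O[Si](CC)(CC)CC)C1=O | intermediate
8 | methyl (4S)-2-hydroxy-4-methyl-5-oxo-4-[(triethylsilyl)oxy]cyclopent-1-ene-1-carboxylate | COC(=O)C1=C(O)C[C@](C)(O[Si](CC)(CC)CC)C1=O | intermediate
9 | methyl (4S)-4-methyl-5-oxo-4-[(triethylsilyl)oxy]-2-{[(trifluoromethyl)sulfonyl]oxy}cyclopent-1-ene-1-carboxylate | COC(=O)C1=C(OS(=O)(=O)C(F)(F)F)C[C@](C)(O[Si](CC)(CC)CC)C1=O | intermediate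
10 | propyne | CC#C | starting material
11 | methyl (4S)-4-methyl-5-oxo-2-(prop-1-yn-1-yl)-4-[(triethylsilyl)oxy]cyclopent-1-ene-1-carboxylate | COC(=O)C1=C(C#CC)C[C@](C)(O[Si](CC)(CC)CC)C1=O | intermediate
12 | methyl (4S)-3-[(dimethylamino)methylidene]-4-methyl-5-oxo-2-(prop-1-yn-1-yl)-4-[(triethylsilyl)oxy]cyclopent-1-ene-1-carboxylate | COC(=O)C1=C(C#CC)C(=CN(C)C)[C@](C)(O[Si](CC)(CC)CC)C1=O | intermediate
13 | methyl (3S)-2-bromo-4-formyl-3-methyl-5-(prop-1-yn-1-yl)-3-[(triethylsilyl)oxy]cyclopenta-1,4-diene-1-carboxylate | BrC1=C(C(=O)OC)C(C#CC)=C(C=O)[C@]1(C)O[Si](CC)(CC)CC | intermediate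
14 | (4S)-4-benzyl-1,3-oxazolidin-2-one | O=C1N[C@@H](Cc2ccccc2)CO1 | starting material
15 | octanoyl chloride | CCCCCCCC(Cl)=O | starting material
16 | (4S)-4-benzyl-3-octanoyl-1,3-oxazolidin-2-one | CCCCCCCC(=O)N1[C@@H](Cc2ccccc2)COC1=O | intermediate
17 | (4S)-4-benzyl-3-[(2S)-2-methyloctanoyl]-1,3-oxazolidin-2-one | CCCCCC[C@H](C)C(=O)N1[C@@H](Cc2ccccc2)COC1=O | intermediate
18 | 4-methoxybenzyl alcohol | COc1ccc(CO)cc1 | starting material
19 | 4-methoxybenzyl (2S)-2-methyloctanoate | CCCCCC[C@H](C)C(=O)OCc1ccc(OC)cc1 | intermediate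
20 | 1-methoxy-4-({[(3S)-3-methylnon-1-en-2-yl]oxy}methyl)benzene | CCCCCC[C@H](C)C(=C)OCc1ccc(OC)cc1 | intermediate
21 | 9-{(2RS,3S)-2-[(4-methoxybenzyl)oxy]-3-methylnonyl}-9-borabicyclo[3.3.1]nonane | CCCCCC[C@H](C)C(CB1C2CCCC1CCC2)OCc1ccc(OC)cc1 | intermediate
22 | methyl (3R)-4-formyl-2-{(2RS,3S)-2-[(4-methoxybenzyl)oxy]-3-methylnonyl}-3-methyl-5-(prop-1-yn-1-yl)-3-[(triethylsilyl)oxy]cyclopenta-1,4-diene-1-carboxylate | CCCCCC[C@H](C)C(OCc1ccc(OC)cc1)CC1=C(C(=O)OC)C(C#CC)=C(C=O)[C@]1(C)O[Si](CC)(CC)CC | intermediate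
23 | methyl (3R)-4-formyl-2-[(2RS,3S)-2-hydroxy-3-methylnonyl]-3-methyl-5-(prop-1-yn-1-yl)-3-[(triethylsilyl)oxy]cyclopenta-1,4-diene-1-carboxylate | CCCCCC[C@H](C)C(O)CC1=C(C(=O)OC)C(C#CC)=C(C=O)[C@]1(C)O[Si](CC)(CC)CC | intermediate
24 | methyl (3R)-4-formyl-3-methyl-2-[(3S)-3-methyl-2-oxononyl]-5-(prop-1-yn-1-yl)-3-[(triethylsilyl)oxy]cyclopenta-1,4-diene-1-carboxylate | CCCCCC[C@H](C)C(=O)CC1=C(C(=O)OC)C(C#CC)=C(C=O)[C@]1(C)O[Si](CC)(CC)CC | intermediate
25 | methyl (6Z,7R)-3,7-dimethyl-6-[(3S)-3-methyl-2-oxononylidene]-7-[(triethylsilyl)oxy]-6,7-dihydrocyclopenta[c]pyran-5-carboxylate | CCCCCC[C@H](C)C(=O)/C=C1/C(C(=O)OC)=C2C=C(C)OC=C2[C@]1(C)O[Si](CC)(CC)CC | intermediate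
26 | methyl (6Z,7R)-7-hydroxy-3,7-dimethyl-6-[(3S)-3-methyl-2-oxononylidene]-6,7-dihydrocyclopenta[c]pyran-5-carboxylate | CCCCCC[C@H](C)C(=O)/C=C1/C(C(=O)OC)=C2C=C(C)OC=C2[C@]1(C)O | target

Total step count: 16. Longest linear sequence: 12 steps (steps 1–7 and 12–16, from 1).

Steps most likely to fail

Step 7. The doubly activated propynyl group of 11 may suffer conjugate addition of tert-butoxide, dimethylamine or bromide. Condensation may also occur at the propargylic methyl instead of the ring methylene, and exchange of oxygen for bromide at the hindered C6 may be slow. The fallback sets out from 11 and comes back at 22; it brings the formyl carbon in as an acetal and activates C6 as a triflate. Et3N and Et3SiOTf should convert 11 into the silyl dienol ether F1. A vinylogous Mukaiyama reaction with HC(OMe)3 and BF3·OEt2 at the free diene terminus C7a should give the keto acetal F2. KN(SiMe3)2 and PhNTf2 should then give the dienyl triflate F3. B-alkyl Suzuki–Miyaura coupling of F3 with 21 under the conditions of step 12 should give the coupled dimethyl acetal F4, and pyridinium tosylate in wet acetone should release the aldehyde 22.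

Step 15. The C5 ester carbonyl or a 5-exo pathway may compete for the gold-activated alkyne, the side-chain enol may lactonise onto the C5 ester with loss of methanol, and the chelating keto aldehyde may sequester the catalyst. The fallback sets out from 23 and comes back at 25; it runs the ring closure one oxidation level earlier, where there is no acidic methylene and no enolisable ketone. With Ph3PAuNTf2 in CH2Cl2 the pyrylium derived from 23 should lose a C1' proton to give the ylidene pyran allylic alcohol F5, and MnO2 oxidation of this allylic alcohol should give 25.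

Step 12. Transmetalation at the tetrasubstituted bromide beside the quaternary carbon may be slow, which would allow protodebromination or beta-hydride loss from the alkylpalladium, and the basic aqueous medium or the borane may attack the aldehyde. The fallback sets out from 13 and 20 and comes back at 24; it makes the C6–C1' bond by addition–elimination of a ketone enolate in place of cross-coupling. Mild aqueous oxalic acid should hydrolyse 20 to (3S)-3-methylnonan-2-one F6. Me3SiOCH2CH2OSiMe3 with catalytic Me3SiOTf should protect 13 as the bromo dioxolane F7. The kinetic lithium enolate of F6 (LiN(iPr)2, THF, −78 °C, two equivalents) should add to C6 of this beta-bromo acrylate and expel bromide to give the keto dioxolane F8, and aqueous oxalic acid should then free the aldehyde 24.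

Further compounds
F1 | step 7 | methyl (3S)-3-methyl-5-(prop-1-yn-1-yl)-2,3-bis[(triethylsilyl)oxy]cyclopenta-1,4-diene-1-carboxylate | COC(=O)C1=C(O[Si](CC)(CC)CC)[C@@](C)(O[Si](CC)(CC)CC)C=C1C#CC
F2 | step 7 | methyl (3RS,4S)-3-(dimethoxymethyl)-4-methyl-5-oxo-2-(prop-1-yn-1-yl)-4-[(triethylsilyl)oxy]cyclopent-1-ene-1-carboxylate | COC(=O)C1=C(C#CC)C(C(OC)OC)[C@](C)(O[Si](CC)(CC)CC)C1=O
F3 | step 7 | methyl (3S)-4-(dimethoxymethyl)-3-methyl-5-(prop-1-yn-1-yl)-3-[(triethylsilyl)oxy]-2-{[(trifluoromethyl)sulfonyl]oxy}cyclopenta-1,4-diene-1-carboxylate | COC(=O)C1=C(OS(=O)(=O)C(F)(F)F)[C@@](C)(O[Si](CC)(CC)CC)C(C(OC)OC)=C1C#CC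
F4 | step 7 | methyl (3R)-4-(dimethoxymethyl)-2-{(2RS,3S)-2-[(4-methoxybenzyl)oxy]-3-methylnonyl}-3-methyl-5-(prop-1-yn-1-yl)-3-[(triethylsilyl)oxy]cyclopenta-1,4-diene-1-carboxylate | CCCCCC[C@H](C)C(OCc1ccc(OC)cc1)CC1=C(C(=O)OC)C(C#CC)=C(C(OC)OC)[C@]1(C)O[Si](CC)(CC)CC
F5 | step 15 | methyl (7R)-6-[(2RS,3S)-2-hydroxy-3-methylnonylidene]-3,7-dimethyl-7-[(triethylsilyl)oxy]-6,7-dihydrocyclopenta[c]pyran-5-carboxylate | CCCCCC[C@H](C)C(O)C=C1C(C(=O)OC)=C2C=C(C)OC=C2[C@]1(C)O[Si](CC)(CC)CC
F6 | step 12 | (3S)-3-methylnonan-2-one | CCCCCC[C@H](C)C(C)=O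
F7 | step 12 | methyl (3S)-2-bromo-4-(1,3-dioxolan-2-yl)-3-methyl-5-(prop-1-yn-1-yl)-3-[(triethylsilyl)oxy]cyclopenta-1,4-diene-1-carboxylate | BrC1=C(C(=O)OC)C(C#CC)=C(C2OCCO2)[C@]1(C)O[Si](CC)(CC)CC
F8 | step 12 | methyl (3R)-4-(1,3-dioxolan-2-yl)-3-methyl-2-[(3S)-3-methyl-2-oxononyl]-5-(prop-1-yn-1-yl)-3-[(triethylsilyl)oxy]cyclopenta-1,4-diene-1-carboxylate | CCCCCC[C@H](C)C(=O)CC1=C(C(=O)OC)C(C#CC)=C(C2OCCO2)[C@]1(C)O[Si](CC)(CC)CC
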